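**Retrosynthetic overview**

- Late stage: the enone C(=O)–Cα bond is cut back to an aryl aldehyde, carried as a 1,3-dithiane on C1', and (E)-β-bromostyrene, which brings ring B ready-made. The C2' oxygen travels as an isopropyl ether and the C4' phenol as a silyl ether.
- Key disconnection: ring A is opened at C4'–C5', C6'–C1' and C3'–C4' to methoxyacetylene and a squarate-derived 4-acyloxy-2-dithianyl-3-isopropoxycyclobutenone (Danheiser benzannulation).
- Feature used: on ring A the consecutive atoms C4' (free OH), C5' (H) and C6' (OMe) are exactly what a ketene carbonyl carbon and the CH and C–OMe carbons of a terminal ynol ether deliver. C3' arrives already carrying the (R)-2-methylbutanoate, so no phenol has to be distinguished from another.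
- The cyclobutenone comes from diisopropyl squarate by addition of 2-lithio-1,3-dithiane, regioselective hydride reduction and esterification with (R)-2-methylbutanoic acid.
- Ring order: ring A is the only ring constructed (step 5); ring B is bought.

Key step: step 5

Assumption (remark on the chemistry): from step 5 onward the (R)-ester sits on a catechol-type oxygen beside a second ring oxygen, so every later step is kept neutral or acidic to prevent 1,2-acyl shift; the carbinol carbons made in steps 2 and 8 are left unassigned because both are erased later.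

**Route**

Step 1
Reactants: 1 diisopropyl squarate; 2 1,3-dithiane
Product: 5 3-(1,3-dithian-2-yl)-4-(propan-2-yloxy)cyclobut-3-ene-1,2-dione, via 2-lithio-1,3-dithiane 3 (not isolated), via hydroxy adduct 4 (not isolated)
Conditions: 2, nBuLi, THF, −30 °C; add to 1, THF, −78 °C; 2 M HCl quench; crude adduct, 12 M HCl (cat.), CH2Cl2, rt
Reagents that add atoms: none
Why: Organolithium 1,2-addition to a squarate ester carbonyl followed by acid-catalysed loss of propan-2-ol (the standard squarate to 3-substituted 4-alkoxycyclobutenedione sequence) should give 5, the dithiane ring being inert to the acid.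

Step 2
Reactants: 5 3-(1,3-dithian-2-yl)-4-(propan-2-yloxy)cyclobut-3-ene-1,2-dione
Product: 6 racemic 2-(1,3-dithian-2-yl)-4-hydroxy-3-(propan-2-yloxy)cyclobut-2-en-1-one
Conditions: LiAlH(OtBu)3, THF, −78 °C; cold sat. aq. NH4Cl
Reagents that add atoms: none
Why: The carbonyl next to the dithianyl carbon is a vinylogous ester, so the bulky, weakly basic hydride should reduce only the ketone-like carbonyl next to the isopropoxy carbon (regioselective 1,2-reduction of an alkoxycyclobutenedione); the new carbinol centre is racemic and irrelevant because it becomes aromatic C3'.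

Step 3
Reactants: 6 racemic 2-(1,3-dithian-2-yl)-4-hydroxy-3-(propan-2-yloxy)cyclobut-2-en-1-one; 7 (R)-2-methylbutanoic acid
Product: 9 3-(1,3-dithian-2-yl)-4-oxo-2-(propan-2-yloxy)cyclobut-2-en-1-yl (2R)-2-methylbutanoate (both epimers at the ring carbinol carbon), via O-acylisourea 8 (not isolated)
Conditions: DCC, DMAP (cat.), CH2Cl2, 0 °C
Reagents that add atoms: none
Why: Steglich esterification under cold, near-neutral conditions avoids the acid that would transpose the hydroxycyclobutenone and should not epimerise the unactivated α-centre of the acid, so the (R) centre is carried in unchanged from 7.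

Step 4
Reactants: 10 chloroacetaldehyde dimethyl acetal
Product: 12 methoxyacetylene, via sodium methoxyacetylide 11 (not isolated)
Conditions: NaNH2 (3 equiv), liq. NH3, −33 °C; evaporate NH3; sat. aq. NaCl, −20 °C; distil into cold toluene
Reagents that add atoms: none
Why: Base-induced double elimination (HCl, then methanol) from a chloroacetal with NaNH2 in liquid ammonia is the established preparation of methoxyacetylene, which is released from its sodium salt by hydrolysis and kept as a cold solution.

Step 5
Reactants: 9 3-(1,3-dithian-2-yl)-4-oxo-2-(propan-2-yloxy)cyclobut-2-en-1-yl (2R)-2-methylbutanoate; 12 methoxyacetylene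
Product: 17 3-(1,3-dithian-2-yl)-6-hydroxy-4-methoxy-2-(propan-2-yloxy)phenyl (2R)-2-methylbutanoate, via vinylketene 13 (not isolated), via vinylcyclobutenone 14 (not isolated), via dienylketene 15 (not isolated), via cyclohexadienone 16 (not isolated)
Conditions: 12 (4 equiv), toluene (dilute), sealed tube, 80–90 °C
Reagents that add atoms: none
Why: Danheiser benzannulation: thermal 4π electrocyclic opening of 9 breaks the ring bond between the carbonyl carbon and the acyloxy-bearing carbon to give vinylketene 13, whose ketene C=C undergoes [2+2] cycloaddition with 12 to give 14, which opens again (4π) to dienylketene 15 and closes to 16, which tautomerises to the phenol. The closest known reaction type is the benzannulation of alkyl- and aryl-substituted cyclobutenones with alkoxyacetylenes to resorcinol monoethers; here the cyclobutenone carries the oxygen pattern of a squarate. Ring A is closed by a thermal disrotatory 6π electrocyclisation that forms C3'–C4', after C4'–C5' and C6'–C1' have been made in the [2+2] event. No stereocentre is created: the epimeric ring carbon of 9 becomes aromatic C3', and the (R) centre is a spectator α to an ester under neutral thermal conditions. The step needs regioselectivity in the [2+2] event, secured by the match between the nucleophilic CH terminus of the ynol ether and the electrophilic ketene carbon (H at C5', OMe at C6'), and it needs a dienylketene that can close, secured because the acyloxy donor rotates outward in the first opening (H, not O-acyl, points into the closing triene) and because the sp3 dithianyl group offers no rival 6π terminus.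

Step 6
Reactants: 17 3-(1,3-dithian-2-yl)-6-hydroxy-4-methoxy-2-(propan-2-yloxy)phenyl (2R)-2-methylbutanoate
Product: 18 6-[(tert-butyldimethylsilyl)oxy]-3-(1,3-dithian-2-yl)-4-methoxy-2-(propan-2-yloxy)phenyl (2R)-2-methylbutanoate
Conditions: TBSOTf, 2,6-lutidine, CH2Cl2, −78 °C
Reagents that add atoms: tert-butyldimethylsilyl trifluoromethanesulfonate, CC(C)(C)[Si](C)(C)OS(=O)(=O)C(F)(F)F
Why: Silyl ether formation with a silyl triflate and a hindered pyridine base at −78 °C should outrun 1,2-acyl shift to the neighbouring oxygen and masks the acidic phenol for the alkylative, organometallic and Lewis-acidic steps that follow.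

Step 7
Reactants: 18 6-[(tert-butyldimethylsilyl)oxy]-3-(1,3-dithian-2-yl)-4-methoxy-2-(propan-2-yloxy)phenyl (2R)-2-methylbutanoate
Product: 19 6-[(tert-butyldimethylsilyl)oxy]-3-formyl-4-methoxy-2-(propan-2-yloxy)phenyl (2R)-2-methylbutanoate
Conditions: MeI (excess), CaCO3, MeCN/H2O 4:1, 40 °C
Reagents that add atoms: water, O
Why: Alkylative dithioacetal hydrolysis (S-methylation, opening to a thionium ion stabilised by the electron-rich aryl group, capture by water) is neither oxidising nor halogenating, so the electron-rich ring, the silyl ether and the hindered aryl ester should survive.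

Step 8
Reactants: 19 6-[(tert-butyldimethylsilyl)oxy]-3-formyl-4-methoxy-2-(propan-2-yloxy)phenyl (2R)-2-methylbutanoate; 20 (E)-β-bromostyrene
Product: 22 6-[(tert-butyldimethylsilyl)oxy]-3-[(2E)-1-hydroxy-3-phenylprop-2-en-1-yl]-4-methoxy-2-(propan-2-yloxy)phenyl (2R)-2-methylbutanoate (both carbinol epimers), via styrylchromium dichloride 21 (not isolated)
Conditions: CrCl2 (4 equiv), NiCl2 (2 mol %), DMF, rt
Reagents that add atoms: none
Why: Nozaki–Hiyama–Kishi reaction: zerovalent nickel formed in situ inserts into the alkenyl bromide, transmetalation to trivalent chromium gives 21 with retention of the (E) geometry, and this weakly basic reagent adds to the aldehyde but not to the aryl ester; the carbinol centre forms without control and is removed in step 9.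

Step 9
Reactants: 22 6-[(tert-butyldimethylsilyl)oxy]-3-[(2E)-1-hydroxy-3-phenylprop-2-en-1-yl]-4-methoxy-2-(propan-2-yloxy)phenyl (2R)-2-methylbutanoate
Product: 23 6-[(tert-butyldimethylsilyl)oxy]-4-methoxy-3-[(2E)-3-phenylprop-2-enoyl]-2-(propan-2-yloxy)phenyl (2R)-2-methylbutanoate
Conditions: MnO2 (activated, excess), CH2Cl2, rt
Reagents that add atoms: none
Why: Activated MnO2 oxidises allylic and benzylic alcohols selectively under neutral conditions (allylic oxidation), which avoids ionisation of this doubly activated carbinol and leaves the (E) alkene untouched.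

Step 10
Reactants: 23 6-[(tert-butyldimethylsilyl)oxy]-4-methoxy-3-[(2E)-3-phenylprop-2-enoyl]-2-(propan-2-yloxy)phenyl (2R)-2-methylbutanoate
Product: 24 6-[(tert-butyldimethylsilyl)oxy]-2-hydroxy-4-methoxy-3-[(2E)-3-phenylprop-2-enoyl]phenyl (2R)-2-methylbutanoate
Conditions: BCl3 (1.5 equiv), CH2Cl2, −78 °C; NaH2PO4/Na2HPO4 buffer (pH 7)
Reagents that add atoms: none
Why: Lewis-acid dealkylation with BCl3 cleaves a secondary alkyl aryl ether far faster than a methyl ether, and chelation between the ketone oxygen and the C2' oxygen directs it to the isopropyl group; the aryl ester, silyl ether and enone should tolerate −78 °C, and the neutral quench avoids base-induced acyl shift and acid-induced flavanone closure.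

Step 11
Reactants: 24 6-[(tert-butyldimethylsilyl)oxy]-2-hydroxy-4-methoxy-3-[(2E)-3-phenylprop-2-enoyl]phenyl (2R)-2-methylbutanoate
Product: 25 2,6-dihydroxy-4-methoxy-3-[(2E)-3-phenylprop-2-enoyl]phenyl (2R)-2-methylbutanoate (target)
Conditions: HF·pyridine, pyridine, THF, 0 °C
Reagents that add atoms: none
Why: Fluoride-mediated desilylation in the acidic HF·pyridine medium frees the C4' phenol without generating a phenoxide, so the neighbouring (R)-2-methylbutanoate should neither migrate nor epimerise.

**Compound list**

1 | diisopropyl squarate | CC(C)OC1=C(OC(C)C)C(=O)C1=O | starting material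
2 | 1,3-dithiane | C1CSCSC1 | starting material
3 | 2-lithio-1,3-dithiane | [Li]C1SCCCS1 | intermediate
4 | racemic 4-(1,3-dithian-2-yl)-4-hydroxy-2,3-di(propan-2-yloxy)cyclobut-2-en-1-one (hydroxy adduct) | CC(C)OC1=C(OC(C)C)C(O)(C2SCCCS2)C1=O | intermediate
5 | 3-(1,3-dithian-2-yl)-4-(propan-2-yloxy)cyclobut-3-ene-1,2-dione | CC(C)OC1=C(C2SCCCS2)C(=O)C1=O | intermediate
6 | racemic 2-(1,3-dithian-2-yl)-4-hydroxy-3-(propan-2-yloxy)cyclobut-2-en-1-one | CC(C)OC1=C(C2SCCCS2)C(=O)C1O | intermediate
7 | (R)-2-methylbutanoic acid | CC[C@@H](C)C(=O)O | starting material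
8 | O-acylisourea from 7 and DCC | CC[C@@H](C)C(=O)OC(=NC1CCCCC1)NC1CCCCC1 | intermediate
9 | 3-(1,3-dithian-2-yl)-4-oxo-2-(propan-2-yloxy)cyclobut-2-en-1-yl (2R)-2-methylbutanoate, both epimers at the ring carbinol carbon | CC[C@@H](C)C(=O)OC1C(OC(C)C)=C(C2SCCCS2)C1=O | intermediate
10 | chloroacetaldehyde dimethyl acetal (2-chloro-1,1-dimethoxyethane) | COC(CCl)OC | starting material
11 | sodium methoxyacetylide | [Na+].[C-]#COC | intermediate
12 | methoxyacetylene | C#COC | intermediate
13 | vinylketene: (1Z)-3-(1,3-dithian-2-yl)-4-oxo-2-(propan-2-yloxy)buta-1,3-dien-1-yl (2R)-2-methylbutanoate | CC[C@@H](C)C(=O)O/C=C(OC(C)C)/C(=C=O)C1SCCCS1 | intermediate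
14 | vinylcyclobutenone: (1Z)-2-[1-(1,3-dithian-2-yl)-2-methoxy-4-oxocyclobut-2-en-1-yl]-2-(propan-2-yloxy)ethenyl (2R)-2-methylbutanoate, racemic at the ring carbon | CC[C@@H](C)C(=O)O/C=C(OC(C)C)/C1(C2SCCCS2)C(=O)C=C1OC | intermediate
15 | dienylketene: (1Z,3Z)-3-(1,3-dithian-2-yl)-4-methoxy-6-oxo-2-(propan-2-yloxy)hexa-1,3,5-trien-1-yl (2R)-2-methylbutanoate | CC[C@@H](C)C(=O)O/C=C(OC(C)C)/C(C1SCCCS1)=C(OC)\C=C=O | intermediate
16 | cyclohexadienone: 5-(1,3-dithian-2-yl)-4-methoxy-2-oxo-6-(propan-2-yloxy)cyclohexa-3,5-dien-1-yl (2R)-2-methylbutanoate | CC[C@@H](C)C(=O)OC1C(=O)C=C(OC)C(C2SCCCS2)=C1OC(C)C | intermediate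
17 | 3-(1,3-dithian-2-yl)-6-hydroxy-4-methoxy-2-(propan-2-yloxy)phenyl (2R)-2-methylbutanoate | CC[C@@H](C)C(=O)Oc1c(O)cc(OC)c(C2SCCCS2)c1OC(C)C | intermediate
18 | 6-[(tert-butyldimethylsilyl)oxy]-3-(1,3-dithian-2-yl)-4-methoxy-2-(propan-2-yloxy)phenyl (2R)-2-methylbutanoate | CC[C@@H](C)C(=O)Oc1c(O[Si](C)(C)C(C)(C)C)cc(OC)c(C2SCCCS2)c1OC(C)C | intermediate
19 | 6-[(tert-butyldimethylsilyl)oxy]-3-formyl-4-methoxy-2-(propan-2-yloxy)phenyl (2R)-2-methylbutanoate | CC[C@@H](C)C(=O)Oc1c(O[Si](C)(C)C(C)(C)C)cc(OC)c(C=O)c1OC(C)C | intermediate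
20 | (E)-β-bromostyrene | Br/C=C/c1ccccc1 | starting material
21 | dichloro[(E)-2-phenylethenyl]chromium | Cl[Cr](Cl)/C=C/c1ccccc1 | intermediate
22 | 6-[(tert-butyldimethylsilyl)oxy]-3-[(2E)-1-hydroxy-3-phenylprop-2-en-1-yl]-4-methoxy-2-(propan-2-yloxy)phenyl (2R)-2-methylbutanoate, both carbinol epimers | CC[C@@H](C)C(=O)Oc1c(O[Si](C)(C)C(C)(C)C)cc(OC)c(C(O)/C=C/c2ccccc2)c1OC(C)C | intermediate
23 | 6-[(tert-butyldimethylsilyl)oxy]-4-methoxy-3-[(2E)-3-phenylprop-2-enoyl]-2-(propan-2-yloxy)phenyl (2R)-2-methylbutanoate | CC[C@@H](C)C(=O)Oc1c(O[Si](C)(C)C(C)(C)C)cc(OC)c(C(=O)/C=C/c2ccccc2)c1OC(C)C | intermediate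
24 | 6-[(tert-butyldimethylsilyl)oxy]-2-hydroxy-4-methoxy-3-[(2E)-3-phenylprop-2-enoyl]phenyl (2R)-2-methylbutanoate | CC[C@@H](C)C(=O)Oc1c(O[Si](C)(C)C(C)(C)C)cc(OC)c(C(=O)/C=C/c2ccccc2)c1O | intermediate
25 | 2,6-dihydroxy-4-methoxy-3-[(2E)-3-phenylprop-2-enoyl]phenyl (2R)-2-methylbutanoate | CC[C@@H](C)C(=O)Oc1c(O)cc(OC)c(C(=O)/C=C/c2ccccc2)c1O | target

**Step count**

Total steps: 11. Longest linear sequence: 10 steps (1, 2, 3, 5, 6, 7, 8, 9, 10, 11) from diisopropyl squarate; step 4 is a one-step side branch.

**Steps most likely to fail**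

Step 5. The vinylketene released from 9 may be consumed by self-condensation, or by acylating the phenol already formed, faster than it is captured by the volatile, weakly nucleophilic ynol ether at the hindered, dithianyl-substituted ketene carbon. Slow 1,2-shift of the ester to the new phenol at 80–90 °C is a second hazard. The fallback sets out from 9 and returns at 17. Compound 9 would be heated in toluene with an excess of commercial 1,1-dimethoxyethene, a more nucleophilic and non-volatile ketene acetal, which should take up the vinylketene in a ketene/ketene acetal [2+2] cycloaddition of the same polarity. This gives the 3,3-dimethoxy-2-vinylcyclobutanone F1. Loss of methanol from F1 on silica gel or with catalytic pyridinium p-toluenesulfonate gives the vinylcyclobutenone 14 as a discrete compound. Brief heating of 14 alone, with no other ketene acceptor present, should complete the 4π opening and 6π closure to 17.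

Step 8. Nickel-mediated activation of the alkenyl bromide may be slow, with reductive homocoupling to the diene competing, and the alkenylchromium reagent may add sluggishly to an aldehyde flanked by two ortho alkoxy groups and deactivated by three oxygen donors. The fallback sets out from 19 and returns at 22. Hydrozirconation of commercial phenylacetylene with Cp2Zr(H)Cl in CH2Cl2 gives chloro[(E)-2-phenylethenyl]zirconocene F2. Transmetalation with Me2Zn at −65 °C gives methyl[(E)-2-phenylethenyl]zinc F3. F3 is added to 19 at 0 °C, with the zirconocene by-product serving as Lewis acid, to give 22 after aqueous work-up. Alkenylzinc reagents of this kind leave aryl esters and silyl ethers untouched.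

Step 10. The Lewis acid may over-react: cleavage of the methyl ether that is also ortho to the ketone, chloride addition to the enone, ring closure of the freed C2' phenol onto the enone during the quench, or Lewis-acid-promoted shift of the ester. The fallback sets out from 19 and returns at the target 25. The isopropyl ether would be cleaved at the aldehyde stage (BCl3, CH2Cl2, −78 °C), where the formyl oxygen offers the same chelation and no enone is present, to give the 2-hydroxybenzaldehyde F4. Silylation of the hydrogen-bonded phenol (TBSOTf, 2,6-lutidine, −78 °C) gives the bis(silyl ether) F5. Nozaki–Hiyama–Kishi addition of 20 (through 21) gives the allylic alcohol F6, and MnO2 gives the enone F7. HF·pyridine then removes both silyl groups in one operation to give 25, so the last unmasking is a mild desilylation.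

**Further compounds**

F1 | step 5 | (1Z)-2-[1-(1,3-dithian-2-yl)-2,2-dimethoxy-4-oxocyclobutyl]-2-(propan-2-yloxy)ethenyl (2R)-2-methylbutanoate | CC[C@@H](C)C(=O)O/C=C(OC(C)C)/C1(C2SCCCS2)C(=O)CC1(OC)OC
F2 | step 8 | chloro[(E)-2-phenylethenyl]bis(cyclopentadienyl)zirconium | Cl[Zr](/C=C/c1ccccc1)(C1C=CC=C1)C1C=CC=C1
F3 | step 8 | methyl[(E)-2-phenylethenyl]zinc | C[Zn]/C=C/c1ccccc1
F4 | step 10 | 6-[(tert-butyldimethylsilyl)oxy]-3-formyl-2-hydroxy-4-methoxyphenyl (2R)-2-methylbutanoate | CC[C@@H](C)C(=O)Oc1c(O[Si](C)(C)C(C)(C)C)cc(OC)c(C=O)c1O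
F5 | step 10 | 2,6-bis[(tert-butyldimethylsilyl)oxy]-3-formyl-4-methoxyphenyl (2R)-2-methylbutanoate | CC[C@@H](C)C(=O)Oc1c(O[Si](C)(C)C(C)(C)C)cc(OC)c(C=O)c1O[Si](C)(C)C(C)(C)C
F6 | step 10 | 2,6-bis[(tert-butyldimethylsilyl)oxy]-3-[(2E)-1-hydroxy-3-phenylprop-2-en-1-yl]-4-methoxyphenyl (2R)-2-methylbutanoate, both carbinol epimers | CC[C@@H](C)C(=O)Oc1c(O[Si](C)(C)C(C)(C)C)cc(OC)c(C(O)/C=C/c2ccccc2)c1O[Si](C)(C)C(C)(C)C
F7 | step 10 | 2,6-bis[(tert-butyldimethylsilyl)oxy]-4-methoxy-3-[(2E)-3-phenylprop-2-enoyl]phenyl (2R)-2-methylbutanoate | CC[C@@H](C)C(=O)Oc1c(O[Si](C)(C)C(C)(C)C)cc(OC)c(C(=O)/C=C/c2ccccc2)c1O[Si](C)(C)C(C)(C)C
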